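Core numbering used throughout: C1 (ketone), C2=C3 (methyl on C3), C4, C5, C6 (CMe2), C7 (O-angelate), C8, C9 (O-isovalerate), C10 (quaternary, methyl), C11; ring A = C1–C2–C3–C4–C5–C11, ring B = C4–C5–C6–C7–C8–C9–C10, cyclobutane = C4–C5–C11–C10.
Retrosynthesis: cut the two ester C–O bonds, then C7–O and the C9 carbinol (back to a C7=C8 enone and a C9 ketone), then the cyclobutane bond C10–C11, then C9–C10 (one-carbon ring enlargement that brings in C10 and its methyl), and last C3–C4 and C5–C11 (Diels–Alder).
Enabling feature: C10 and C11 are each α to a carbonyl-level carbon (C9 and C1), so the C10–C11 bond joins two enolate carbons across a 1,4-dioxygen pattern. In the cis-fused bicycle of rings A and B they lie on one face, and with C7=C8 and C2=C3 unsaturated they are the only α′ positions that can be deprotonated.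
Forward: ring A by cycloaddition onto 4,4-dimethylcyclohexenone; ring B enlarged from six to seven members; both enones placed by Saegusa–Ito oxidation; oxidative coupling of the bis(enol silane) closes the cyclobutane; then O7 (conjugate borylation–oxidation), O9 (Evans–Tishchenko) and the two esters.
Stereochemistry: C4/C5 from a catalyst-controlled suprafacial (cis) Diels–Alder; C10/C11 dictated by the cis ring fusion; C7 from ligand-controlled boron delivery; C9 from hydride delivered intramolecularly from O7 (trans diol); the Z geometry of the angelate comes with angelic acid.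

Key step: step 6

Assumption: the (S)-prolinol-derived oxazaborolidinium salt of step 2 and (R)-DTBM-SEGPHOS in step 7 are written as the antipodes taken to give the required sense; should either induce the opposite sense, its mirror image is used and nothing else changes.

Step 1
Reactants: 1 (E)-pent-3-en-2-one
Product: 2 (E)-2-(tert-butyldimethylsilyloxy)penta-1,3-diene
Conditions: TBSOTf (1.1 equiv), Et3N (1.5 equiv), Et2O, 0 °C
Reagents that add atoms: tert-butyldimethylsilyl trifluoromethanesulfonate, CC(C)(C)[Si](C)(C)OS(=O)(=O)C(F)(F)F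
Why: Soft enolisation (O-silylation, then loss of an acetyl proton to the amine) should give the cross-conjugated silyl dienol ether with the E alkene untouched.

Step 2
Reactants: 3 4,4-dimethylcyclohex-2-en-1-one; 2 (E)-2-(tert-butyldimethylsilyloxy)penta-1,3-diene
Product: 4 cis-fused cycloadduct (4aR,8S,8aS)-6-(tert-butyldimethylsilyloxy)-4,4,8-trimethyl-3,4,4a,5,8,8a-hexahydronaphthalen-1(2H)-one
Conditions: oxazaborolidinium triflimide from (S)-α,α-diphenylprolinol, o-tolylboronic acid and HN(SO2CF3)2 (20 mol%), 2 (1.5 equiv), CH2Cl2, −40 → −10 °C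
Reagents that add atoms: none
Why: Catalytic enantioselective Diels–Alder reaction in which the cationic boron Lewis acid activates the enone and shields one face, the CH2 terminus of the diene (C11) bonds to the β carbon (C5) and the methyl-bearing terminus (C3) to the α carbon (C4), so that suprafacial addition gives the cis ring fusion with C4 and C5 set by the catalyst (the C3 centre is removed in step 5).

Step 3
Reactants: 4 cis-fused cycloadduct; 5 1,1-dibromoethane
Product: 6 1-(1,1-dibromoethyl) carbinol at C9 of the cycloadduct
Conditions: 5 (1.5 equiv), LiN(i-Pr)2 (1.5 equiv) added at −95 °C, THF; NH4Cl aq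
Reagents that add atoms: none
Why: Carbonyl addition of an α-haloalkyllithium: 1,1-dibromoethyllithium formed in the flask should add to the only ketone (C9) while the silyl enol ether is inert, and the configuration of the new carbinol centre is irrelevant because it is lost in step 4.

Step 4
Reactants: 6 1-(1,1-dibromoethyl) carbinol
Product: 8 ring-enlarged cis-fused ketone (C9 ketone; C10 methyl; ring A silyl enol ether kept), via lithium enolate 7 (not isolated)
Conditions: n-BuLi (2.2 equiv), THF, −95 → 0 °C; NH4Cl aq
Reagents that add atoms: none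
Why: β-Oxido carbenoid ring enlargement (a semipinacol-type one-carbon homologation): O-deprotonation and Br/Li exchange give a carbenoid in which the more substituted ring-fusion carbon C4 should migrate with retention onto the carbenoid carbon, which becomes C10 with its methyl, and the resulting C9/C10 enolate is protonated on work-up (C10 need not be controlled).

Step 5
Reactants: 8 ring-enlarged cis-fused ketone
Product: 10 cis-fused bis-enone (4S,5R)-3,6,6,10-tetramethylbicyclo[5.4.0]undeca-2,7-diene-1,9-dione (core numbering; C10 epimers), via bis(silyl enol ether) 9 (not isolated)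
Conditions: LiN(i-Pr)2 (1.2 equiv), Me3SiCl, THF, −78 °C; then Pd(OAc)2 (2.4 equiv), MeCN, 23 °C
Reagents that add atoms: none
Why: Kinetic deprotonation should take the C8 methylene and not the C10 methine, and Saegusa–Ito oxidation by divalent palladium of both enol silanes (the new C8=C9 one and the C1=C2 one kept from the cycloaddition), with β-hydride loss from C7 and C3, places the two enone double bonds regiospecifically.

Step 6
Reactants: 10 cis-fused bis-enone
Product: 12 cage bis-enone (4R,5S,10R,11R)-3,3,7,11-tetramethyltricyclo[5.4.0.0(2,8)]undeca-4,10-diene-6,9-dione (descriptors in core numbering), via bis(silyloxy diene) 11 (not isolated)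
Conditions: LiN(i-Pr)2 (2.4 equiv), Me3SiCl (3 equiv), THF, −78 → −40 °C; solvent switch; (NH4)2Ce(NO3)6 (2.2 equiv), NaHCO3 (4 equiv), MeCN–EtCN, −30 °C
Reagents that add atoms: none
Why: Proposed new method: kinetic double deprotonation can only take H10 and H11 (C8 and C2 are sp2, C6 is quaternary), and silylation gives two 2-silyloxy dienes; tetravalent cerium removes one electron from the more electron-rich, fully substituted C9=C10 enol silane, the radical cation is attacked through C11 by the ring A enol silane, and a second oxidation with loss of both silyl groups returns the two enones. The closest known reaction type is the intramolecular oxidative coupling of bis-enolates or bis(silyl enol ethers) to 1,4-diketones, established for five- and six-membered rings but hardly ever for four. The cyclobutane C4–C5–C11–C10 closes in a 4-exo mode, C10 of the radical cation adding to the C11 terminus of the C11=C1 double bond. C10 and C11 are not set by a reagent: in the cis-fused bicycle the two carbons can bond only when they are gauche about C4–C5, which puts rings A and B on opposite faces of the new ring and gives 10R,11R (H11 syn to H4, C10-methyl syn to H5). The step needs C–C bond formation to outrun desilylation, nitrate trapping and intermolecular coupling; the two-atom tether (C4, C5) holds the partners within bonding distance, and the regiochemistry is secure because neither enone has another enolisable position.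

Step 7
Reactants: 12 cage bis-enone
Product: 14 (7R)-7-hydroxy cage ketone (C9 ketone; ring A enone), via pinacol boronate 13 (not isolated)
Conditions: CuCl (5 mol%), NaOt-Bu (10 mol%), (R)-DTBM-SEGPHOS (6 mol%), B2pin2 (1.1 equiv), MeOH (2 equiv), THF, 0 °C; then NaBO3·4H2O, THF–H2O, 23 °C
Reagents that add atoms: sodium perborate tetrahydrate (NaBO3·4H2O), [Na+].[Na+].O[B-]1(O)OO[B-](O)(O)OO1
Why: Copper-catalysed enantioselective conjugate borylation of the less substituted enone (β-monosubstituted C7 against the fully substituted C3 of ring A), followed by oxidation of the C–B bond with retention, should give the β-hydroxy ketone; because the two faces of C7 are flanked almost equally by H4 and H11, the chiral bisphosphine on monovalent copper decides the face and places boron, and hence oxygen, on the C4 side (7R).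

Step 8
Reactants: 14 (7R)-7-hydroxy cage ketone
Product: 15 (7R,9R)-7-methoxyacetate 9-alcohol
Conditions: MeOCH2CHO (5 equiv), SmI2 (30 mol%), THF, −10 °C
Reagents that add atoms: methoxyacetaldehyde, COCC=O
Why: Evans–Tishchenko reduction, in which the hemiacetal formed at O7 is held by trivalent samarium and delivers hydride to the C9 carbonyl on the face of O7, so that the new C9 hydroxyl is trans to O7 (9R) and O7 leaves as the methoxyacetate, while the ring A enone has no β-hydroxyl and should not be reduced.

Step 9
Reactants: 15 (7R,9R)-7-methoxyacetate 9-alcohol; 16 3-methylbutanoic (isovaleric) anhydride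
Product: 17 7-methoxyacetate 9-isovalerate
Conditions: DMAP (0.5 equiv), Et3N, CH2Cl2, 23 → 40 °C
Reagents that add atoms: none
Why: DMAP-catalysed acyl transfer to the only free hydroxyl (C9), with acyl migration ruled out by the trans-1,3 relationship of O7 and O9 across ring B.

Step 10
Reactants: 17 7-methoxyacetate 9-isovalerate
Product: 18 7-alcohol 9-isovalerate
Conditions: Yb(OTf)3 (20 mol%), MeOH, 0 → 23 °C
Reagents that add atoms: none
Why: Lewis acid-catalysed transesterification that is selective for the chelating α-alkoxy ester: trivalent ytterbium binds the methoxyacetate in bidentate fashion and methanol removes it, while the hindered, non-chelating isovalerate next to the quaternary C10 should stay.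

Step 11
Reactants: 18 7-alcohol 9-isovalerate; 19 angelic acid ((Z)-2-methylbut-2-enoic acid)
Product: 20 CNP0240547.2 (7-O-angeloyl 9-O-isovaleroyl diester; 4R,5S,7R,9R,10R,11R in core numbering)
Conditions: 19, 2,4,6-Cl3C6H2COCl, Et3N, toluene, 23 °C; then 18, toluene, 80 °C
Reagents that add atoms: none
Why: Yamaguchi esterification through the mixed anhydride with 2,4,6-trichlorobenzoic acid, run without DMAP so that the Z (angelate) geometry is not isomerised to the tiglate by reversible conjugate addition, acylates O7 with retention at C7.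

Compound list
1 | (E)-pent-3-en-2-one | C/C=C/C(C)=O | starting material
2 | (E)-2-(tert-butyldimethylsilyloxy)penta-1,3-diene | C/C=C/C(=C)O[Si](C)(C)C(C)(C)C | intermediate
3 | 4,4-dimethylcyclohex-2-en-1-one | CC1(C)CCC(=O)C=C1 | starting material
4 | (4aR,8S,8aS)-6-(tert-butyldimethylsilyloxy)-4,4,8-trimethyl-3,4,4a,5,8,8a-hexahydronaphthalen-1(2H)-one; cis-fused, H4a/H8/H8a syn (core: C9 ketone, C1 silyl enol ether) | C1CC(=O)[C@H]2[C@@H](C)C=C(O[Si](C)(C)C(C)(C)C)C[C@H]2C1(C)C | intermediate
5 | 1,1-dibromoethane | CC(Br)Br | starting material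
6 | 6-(tert-butyldimethylsilyloxy)-1-(1,1-dibromoethyl)-4,4,8-trimethyl-1,2,3,4,4a,5,8,8a-octahydronaphthalen-1-ol; ring stereocentres as in 4, carbinol centre uncontrolled | C1CC(O)(C(C)(Br)Br)[C@H]2[C@@H](C)C=C(O[Si](C)(C)C(C)(C)C)C[C@H]2C1(C)C | intermediate
7 | lithium enolate of 8 (C9–OLi, C9=C10) | C1CC(O[Li])=C(C)[C@H]2[C@@H](C)C=C(O[Si](C)(C)C(C)(C)C)C[C@H]2C1(C)C | intermediate
8 | cis-fused 1-(tert-butyldimethylsilyloxy)-3,6,6,10-tetramethylbicyclo[5.4.0]undec-1-en-9-one (core numbering; C4/C5 as in 4, C10 epimers) | C1CC(=O)C(C)[C@H]2[C@@H](C)C=C(O[Si](C)(C)C(C)(C)C)C[C@H]2C1(C)C | intermediate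
9 | 1-(tert-butyldimethylsilyloxy)-9-(trimethylsilyloxy)-3,6,6,10-tetramethylbicyclo[5.4.0]undeca-1,8-diene (core numbering) | C1C=C(O[Si](C)(C)C)C(C)[C@H]2[C@@H](C)C=C(O[Si](C)(C)C(C)(C)C)C[C@H]2C1(C)C | intermediate
10 | (4S,5R)-3,6,6,10-tetramethylbicyclo[5.4.0]undeca-2,7-diene-1,9-dione (core numbering; cis-fused, C10 epimers) | C1=CC(=O)C(C)[C@H]2C(C)=CC(=O)C[C@H]2C1(C)C | intermediate
11 | 1,9-bis(trimethylsilyloxy)-3,6,6,10-tetramethylbicyclo[5.4.0]undeca-1(11),2,7,9-tetraene (core numbering; ring fusion as in 10) | C1=CC(O[Si](C)(C)C)=C(C)[C@H]2C(C)=CC(O[Si](C)(C)C)=C[C@H]2C1(C)C | intermediate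
12 | cage bis-enone, 10 with the C10–C11 bond, (4R,5S,10R,11R) in core numbering; 3,3,7,11-tetramethyltricyclo[5.4.0.0(2,8)]undeca-4,10-diene-6,9-dione | C1=CC(=O)[C@@]2(C)[C@@H]3C(=O)C=C(C)[C@H]2[C@@H]3C1(C)C | intermediate
13 | C7 pinacol boronate of the cage (boron on the C4 side; C9 ketone, ring A enone) | CC1(C)OB(OC1(C)C)[C@@H]1CC(=O)[C@@]2(C)[C@@H]3C(=O)C=C(C)[C@H]2[C@@H]3C1(C)C | intermediate
14 | (7R)-7-hydroxy cage ketone (C9 ketone, ring A enone) | O[C@@H]1CC(=O)[C@@]2(C)[C@@H]3C(=O)C=C(C)[C@H]2[C@@H]3C1(C)C | intermediate
15 | (7R,9R)-7-methoxyacetoxy-9-hydroxy cage enone | COCC(=O)O[C@@H]1C[C@@H](O)[C@@]2(C)[C@@H]3C(=O)C=C(C)[C@H]2[C@@H]3C1(C)C | intermediate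
16 | 3-methylbutanoic (isovaleric) anhydride | CC(C)CC(=O)OC(=O)CC(C)C | starting material
17 | (7R,9R)-7-methoxyacetoxy-9-isovaleroyloxy cage enone | COCC(=O)O[C@@H]1C[C@@H](OC(=O)CC(C)C)[C@@]2(C)[C@@H]3C(=O)C=C(C)[C@H]2[C@@H]3C1(C)C | intermediate
18 | (7R,9R)-7-hydroxy-9-isovaleroyloxy cage enone | O[C@@H]1C[C@@H](OC(=O)CC(C)C)[C@@]2(C)[C@@H]3C(=O)C=C(C)[C@H]2[C@@H]3C1(C)C | intermediate
19 | angelic acid, (Z)-2-methylbut-2-enoic acid | C/C=C(/C)C(=O)O | starting material
20 | CNP0240547.2, 7-O-angeloyl 9-O-isovaleroyl diester of the cage enone, (4R,5S,7R,9R,10R,11R) in core numbering | C/C=C(/C)C(=O)O[C@@H]1C[C@@H](OC(=O)CC(C)C)[C@@]2(C)[C@@H]3C(=O)C=C(C)[C@H]2[C@@H]3C1(C)C | target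

Total step count: 11. Longest linear sequence: 11 steps (1 to 20, steps 1–11; 10 steps from enone 3).

Steps most likely to fail

First, step 6. Closure of the four-membered ring may be slower than loss of silicon from the radical cation, nitrate trapping at C10 or intermolecular coupling, so that 10 or its α-oxygenated derivatives are returned. The fallback uses two-electron chemistry only and runs from 10 to 12. LiN(i-Pr)2 (1.05 equiv) and Me3SiCl at −78 °C should silylate the faster-formed ring A dienolate to the ring A mono(silyloxy diene) F1. N-Bromosuccinimide should brominate it at C11 from the face away from ring B to give the 11-bromo bis-enone F2. KOt-Bu in THF/t-BuOH then forms the C10 enolate under equilibrating conditions; it displaces bromide with inversion at C11 (4-exo-tet enolate alkylation, the classical closure of pinane-type cyclobutanes) and gives 12.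

Second, step 2. The β carbon next to the quaternary centre may be activated too weakly by the bulky chiral Lewis acid, so that diene decomposition or an unselective background pathway erodes conversion and face selectivity. The fallback moves the source of chirality to a resident stereocentre and runs from enone 3 (with diene 2) to bis-enone 10.
- DDQ dehydrogenation of 3 gives 4,4-dimethylcyclohexa-2,5-dienone F3.
- Copper-catalysed enantioselective conjugate borylation (CuCl, NaOt-Bu, chiral bisphosphine, B2pin2, MeOH) gives the boronate F4, and NaBO3 oxidation gives the (R)-hydroxy enone F5.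
- TBSCl/imidazole gives the silyl ether F6.
- Cycloaddition with 2 under an achiral Lewis acid (AlBr3/AlMe3) should take place anti to the silyloxy group and give the cis-fused adduct F7.
- Ring enlargement as in steps 3 and 4 passes through the dibromo carbinol F8 and the lithium enolate F9 to the seven-membered ketone F10.
- Pd(OAc)2 converts the ring A enol silane into the enone of the silyloxy enedione F11.
- DBU (toluene, heat) eliminates the silanol and returns 10.

Third, step 7. Boron may be delivered to both faces of C7, because the two flanks of the ring B enone are nearly alike and ligand control may not be transmitted, or it may also add to the ring A enone. The fallback replaces boron delivery by epoxidation and reductive opening and runs from 12 to 14. Nucleophilic epoxidation of the disubstituted ring B enone (t-BuOOH, DBU) gives the 7,8-epoxy ketone F12; its face is decided during the reversible peroxide addition and can be steered with a chiral phase-transfer catalyst. SmI2 (THF/MeOH, −90 °C) then cleaves the C8–O bond to give 14.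

Further compounds
F1 | step 6 | ring A mono(trimethylsilyloxy diene) of 10 | C1=CC(=O)C(C)[C@H]2C(C)=CC(O[Si](C)(C)C)=C[C@H]2C1(C)C
F2 | step 6 | 11-bromo bis-enone (bromine anti to ring B) | C1=CC(=O)C(C)[C@H]2C(C)=CC(=O)[C@H](Br)[C@H]2C1(C)C
F3 | step 2 | 4,4-dimethylcyclohexa-2,5-dien-1-one | CC1(C)C=CC(=O)C=C1
F4 | step 2 | 5-(pinacolboryl)-4,4-dimethylcyclohex-2-en-1-one (boron on the face that becomes the R alcohol) | CC1(C)OB(OC1(C)C)[C@@H]1CC(=O)C=CC1(C)C
F5 | step 2 | (R)-5-hydroxy-4,4-dimethylcyclohex-2-en-1-one | O[C@@H]1CC(=O)C=CC1(C)C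
F6 | step 2 | (R)-5-(tert-butyldimethylsilyloxy)-4,4-dimethylcyclohex-2-en-1-one | CC(C)(C)[Si](C)(C)O[C@@H]1CC(=O)C=CC1(C)C
F7 | step 2 | 7-silyloxy analogue of 4 (core C7, 7R; diene added anti to the silyloxy group) | CC(C)(C)[Si](C)(C)O[C@@H]1CC(=O)[C@H]2[C@@H](C)C=C(O[Si](C)(C)C(C)(C)C)C[C@H]2C1(C)C
F8 | step 2 | 7-silyloxy analogue of 6 | CC(C)(C)[Si](C)(C)O[C@@H]1CC(O)(C(C)(Br)Br)[C@H]2[C@@H](C)C=C(O[Si](C)(C)C(C)(C)C)C[C@H]2C1(C)C
F9 | step 2 | 7-silyloxy analogue of 7 | CC(C)(C)[Si](C)(C)O[C@@H]1CC(O[Li])=C(C)[C@H]2[C@@H](C)C=C(O[Si](C)(C)C(C)(C)C)C[C@H]2C1(C)C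
F10 | step 2 | 7-silyloxy analogue of 8 | CC(C)(C)[Si](C)(C)O[C@@H]1CC(=O)C(C)[C@H]2[C@@H](C)C=C(O[Si](C)(C)C(C)(C)C)C[C@H]2C1(C)C
F11 | step 2 | (7R)-7-(tert-butyldimethylsilyloxy)-3,6,6,10-tetramethylbicyclo[5.4.0]undec-2-ene-1,9-dione (core numbering; cis-fused, C10 epimers) | CC(C)(C)[Si](C)(C)O[C@@H]1CC(=O)C(C)[C@H]2C(C)=CC(=O)C[C@H]2C1(C)C
F12 | step 7 | 7,8-epoxy ketone of 12 (oxygen on the C4 side) | O1[C@@H]2[C@H]1C(=O)[C@@]3(C)[C@@H]4C(=O)C=C(C)[C@H]3[C@@H]4C2(C)C
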